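**Retrosynthetic overview**
- The C5–OOH / C4=CH2 unit comes from a last-step Schenck ene reaction on the isolated (E)-C4=C5 alkene of ovatodiolide.
- The 14-membered ring, the α-methylene lactone and C1 come from one C1–C2 bond-forming radical macrocyclisation. A primary C2 radical adds to the β-carbon of a 3-(phenylsulfonylmethyl)butenolide and expels PhSO2•.
- Both butenolides come from one double RCM of an unsymmetrical bis(2-substituted acrylate) of a (3R,7R)-nona-1,4,8-triene-3,7-diol.
- The triene-diol core comes from 2 × acrolein, propargyl bromide and a methyl group, by asymmetric propargylation, methylalumination/iodination and asymmetric Ni/Cr coupling. The two esters are installed one after the other.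
- The side-chain acid comes from methyl 1-methylcyclopropyl ketone and 2-(bromomethyl)acrylic acid. Ring order: the two butenolides form together, then the macrocycle.

Assumption: the SMILES is taken as definitive. In cembrane numbering it is 1R,5R,10R,14S, where C1 is the lactone β-CH, C14 the lactone O–CH, C10 the butenolide O–CH and C5 the CH–OOH.

**Step 1**
Reactants: 1, 1-(1-methylcyclopropyl)ethan-1-one; 2, 2-(bromomethyl)acrylic acid
Product: 3, 2-methylidene-5-(1-methylcyclopropyl)-5-oxopentanoic acid
Conditions: 1 (2.2 equiv), LDA (2.2 equiv), THF, −78 °C; then 2 (1.0 equiv), −78 → 0 °C; H3O+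
Reagents that add atoms: none
Why: Enolate allylation: the ketone has a single enolisable site, the first equivalent of enolate only deprotonates the acid, and SN2 and SN2′ attack on the allylic bromide give the same product.

**Step 2**
Reactants: 3
Product: 4, (±)-5-hydroxy-2-methylidene-5-(1-methylcyclopropyl)pentanoic acid (used crude; any δ-lactone formed converges in step 3)
Conditions: NaBH4, aq NaOH/EtOH, 0 °C → rt; acidify to pH 4
Reagents that add atoms: none
Why: Borohydride 1,2-reduction of the ketone; the acrylate is protected as its carboxylate, and the racemic carbinol centre is destroyed in the next step.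

**Step 3**
Reactants: 4
Product: 5, (E)-8-iodo-6-methyl-2-methylideneoct-5-enoic acid
Conditions: MgI2 (3 equiv, from Mg/I2), Et2O–toluene, 35–40 °C; aq Na2S2O3, then pH 3
Reagents that add atoms: magnesium iodide, [Mg+2].[I-].[I-]
Why: Julia–Johnson cyclopropylcarbinyl-to-homoallyl rearrangement: ionisation at the secondary carbinol next to a 1-methylcyclopropane with iodide attack on a ring CH2 gives the primary iodide, and the (E)-trisubstituted alkene forms because the chain sits away from the ring in the bisected transition state.

**Step 4**
Reactants: 2
Product: 6, 2-[(phenylsulfonyl)methyl]acrylic acid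
Conditions: PhSO2Na (1.5 equiv), MeOH, reflux; H3O+
Reagents that add atoms: sodium benzenesulfinate, [Na+].[O-]S(=O)c1ccccc1
Why: S-alkylation of a sulfinate by an activated allylic bromide, where SN2 and SN2′ are degenerate.

**Step 5**
Reactants: 7, acrolein; 8, propargyl bromide
Product: 9, (R)-hex-1-en-5-yn-3-ol
Conditions: CrCl2 (10 mol %), chiral oxazoline–sulfonamide ligand (11 mol %, antipode giving R), proton sponge, Mn, Cp2ZrCl2, LiCl, MeCN, rt
Reagents that add atoms: none
Why: Catalytic asymmetric Nozaki–Hiyama propargylation: allenyl-Cr(III) adds SE2′ to the aldehyde inside the chiral ligand sphere and sets C10, and Cp2ZrCl2 replaces TMSCl so that acrolein is not diverted to a siloxyallyl-chromium species.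

**Step 6**
Reactants: 9
Product: 10, (3R,5E)-6-iodo-5-methylhexa-1,5-dien-3-ol
Conditions: Me3Al (3 equiv), Cp2ZrCl2 (0.25 equiv), CH2Cl2, 0 °C → rt; then I2, THF, −30 °C
Reagents that add atoms: trimethylaluminium, C[Al](C)C; iodine, II
Why: Negishi Zr-catalysed syn-methylalumination of the terminal alkyne followed by iodinolysis with retention fixes the (E)-C12=C13 geometry; the alcohol reacts as its aluminium alkoxide, the vinyl group is inert and C10 is untouched.

**Step 7**
Reactants: 10; 5
Product: 11, (3R,5E)-6-iodo-5-methylhexa-1,5-dien-3-yl (E)-8-iodo-6-methyl-2-methylideneoct-5-enoate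
Conditions: EDCI, DMAP (0.2 equiv), CH2Cl2, 0 °C → rt
Reagents that add atoms: none
Why: Steglich esterification at oxygen, so C10 keeps its configuration and both iodides and all alkenes are spectators.

**Step 8**
Reactants: 11; 7, acrolein
Product: 12, (3R,4E,7R)-3-hydroxy-5-methylnona-1,4,8-trien-7-yl (E)-8-iodo-6-methyl-2-methylideneoct-5-enoate
Conditions: CrCl2 (3.5 equiv), chiral oxazoline–sulfonamide ligand (3.8 equiv), Et3N, NiCl2 (1 mol %), acrolein (4 equiv), THF, rt (no Mn, no Co)
Reagents that add atoms: none
Why: Asymmetric Nozaki–Hiyama–Kishi alkenylation: Ni inserts only into the C(sp2)–I bond with retention of geometry, the primary alkyl iodide needs Co co-catalysis to react with Cr(II), esters are tolerated, and the ligand on Cr sets the C14 carbinol under reagent control.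

**Step 9**
Reactants: 12; 6
Product: 13, (3R,4E,7R)-5-methyl-3-{[2-(phenylsulfonylmethyl)acryloyl]oxy}nona-1,4,8-trien-7-yl (E)-8-iodo-6-methyl-2-methylideneoct-5-enoate
Conditions: EDCI, DMAP (0.1 equiv), CH2Cl2, −10 → 0 °C
Reagents that add atoms: none
Why: Steglich esterification under cold, nearly neutral conditions acylates the bis-allylic alcohol at oxygen without ionisation, so C14 is retained, and any sulfinate addition–elimination on the acrylate is degenerate.

**Step 10**
Reactants: 13
Product: 14, (S)-5-{(E)-3-[(R)-4-((E)-6-iodo-4-methylhex-3-en-1-yl)-5-oxo-2,5-dihydrofuran-2-yl]-2-methylprop-1-en-1-yl}-3-[(phenylsulfonyl)methyl]furan-2(5H)-one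
Conditions: Hoveyda–Grubbs II (2 × 5 mol %), 1,4-benzoquinone (20 mol %), toluene, 60 °C, 5 mM, Ar sparge
Reagents that add atoms: none
Why: Double ring-closing metathesis: each terminal vinyl carbene closes on its own 2-substituted acrylate to give a five-membered butenolide, the vinyl–vinyl closure would need an (E)-cycloheptene, the trisubstituted alkenes are spectators and both stereocentres are untouched.

**Step 11 (key step)**
Reactants: 14
Product: 15, ovatodiolide (1R,10R,14S; 4E,12E)
Conditions: 14 added over 10 h to (Bu3Sn)2 (1.5 equiv), degassed benzene (final 0.5 mM), sunlamp, 20–25 °C (water-cooled)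
Reagents that add atoms: none
Why: Proposed new method: Bu3Sn• abstracts the primary iodine, and the nucleophilic C2 radical (barred by the E-alkene from 1,5-H shift and small-ring closure) adds to the electrophilic butenolide β-carbon anti to the C14 alkenyl group, setting C1 trans to C14; the tertiary α-acyl radical then expels PhSO2•, which makes the closure irreversible, reveals the exo-methylene and carries the chain through the ditin with no H-donor present; the closest known reaction types are 14-endo radical macrocyclisations of ω-iodo enones in cembranoid work, SH2′ allyl transfer from 2-(sulfonylmethyl)- or 2-(stannylmethyl)acrylates, and anti-selective Giese additions to 5-substituted butenolides.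

**Step 12**
Reactants: 15
Product: 16, 4-methylene-5β-hydroperoxyovatodiolide (1R,5R,10R,14S)
Conditions: O2, TPP (1 mol %), CH2Cl2, white LED, −10 °C, stop at about 80 % conversion; chromatography
Reagents that add atoms: dioxygen, O=O
Why: Schenck ene reaction: singlet oxygen attacks only the electron-rich isolated C4=C5 alkene (C12=C13 is deactivated by the allylic acyloxy group and the two enoates are inert), the cis effect limits H-abstraction to the C4-methyl or C6 side, C5–O bonding with methyl-H abstraction gives the exocyclic methylene, attack on the exposed outer face of the macrocyclic alkene is expected to set 5R, and the 4-hydroperoxy-5-ene regioisomer is separated.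

**Compound list**

| No. | Name | SMILES | Role |
|---|---|---|---|
| 1 | 1-(1-methylcyclopropyl)ethan-1-one | CC(=O)C1(C)CC1 | starting material |
| 2 | 2-(bromomethyl)acrylic acid | C=C(CBr)C(=O)O | starting material |
| 3 | 2-methylidene-5-(1-methylcyclopropyl)-5-oxopentanoic acid | C=C(CCC(=O)C1(C)CC1)C(=O)O | intermediate |
| 4 | (±)-5-hydroxy-2-methylidene-5-(1-methylcyclopropyl)pentanoic acid | C=C(CCC(O)C1(C)CC1)C(=O)O | intermediate |
| 5 | (E)-8-iodo-6-methyl-2-methylideneoct-5-enoic acid | C=C(CC/C=C(\C)CCI)C(=O)O | intermediate |
| 6 | 2-[(phenylsulfonyl)methyl]acrylic acid | C=C(CS(=O)(=O)c1ccccc1)C(=O)O | intermediate |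
| 7 | acrolein | C=CC=O | starting material |
| 8 | propargyl bromide | C#CCBr | starting material |
| 9 | (R)-hex-1-en-5-yn-3-ol | C#CC[C@@H](O)C=C | intermediate |
| 10 | (3R,5E)-6-iodo-5-methylhexa-1,5-dien-3-ol | I/C=C(\C)C[C@@H](O)C=C | intermediate |
| 11 | C10 ester, vinyl iodide / alkyl iodide | I/C=C(\C)C[C@@H](OC(=O)C(=C)CC/C=C(\C)CCI)C=C | intermediate |
| 12 | C14 bis-allylic alcohol | C=C[C@@H](O)/C=C(\C)C[C@@H](OC(=O)C(=C)CC/C=C(\C)CCI)C=C | intermediate |
| 13 | bis-acrylate | C=C[C@@H](OC(=O)C(=C)CS(=O)(=O)c1ccccc1)/C=C(\C)C[C@@H](OC(=O)C(=C)CC/C=C(\C)CCI)C=C | intermediate |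
| 14 | bis-butenolide iodo-sulfone | O=C1O[C@@H](/C=C(\C)C[C@@H]2C=C(CC/C=C(\C)CCI)C(=O)O2)C=C1CS(=O)(=O)c1ccccc1 | intermediate |
| 15 | ovatodiolide | C=C1C(=O)O[C@H]2/C=C(\C)C[C@@H]3C=C(CC/C=C(\C)CC[C@H]12)C(=O)O3 | intermediate |
| 16 | 4-methylene-5β-hydroperoxyovatodiolide | C=C1C(=O)O[C@H]2/C=C(\C)C[C@@H]3C=C(CC[C@@H](OO)C(=C)CC[C@H]12)C(=O)O3 | target |

**Total step count:** 12.
**Longest linear sequence:** 9 steps (steps 1, 2, 3, 7, 8, 9, 10, 11, 12).

**Three steps most likely to fail**

1. **Step 11.**
   - Risks:
     - The 14-membered closure onto a β-CH of a trisubstituted butenolide may be slow.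
     - The C4=C5 geometry may partly scramble through the homoallyl/cyclopropylcarbinyl radical equilibrium.
     - The radical may abstract the weak C14–H.
     - The radical may add to the α-methylene lactone of the product.
   - Fallback: separate the two events.
     - Run the same sulfone-fragmentation allyl transfer intermolecularly. The partners are an ester of iodide 5 and an excess of the left-hand sulfonylbutenolide bearing a silylated C10 vinyl carbinol.
     - Close the ring by Shiina macrolactonisation at the C10 oxygen.
     - Form the second butenolide by transannular RCM.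
2. **Step 12.**
   - Risks: about 1:1 regiochemistry against the 4-hydroperoxy-5-ene, and facial selectivity that rests only on macrocycle conformation.
   - Fallback: build the C5–O bond in stages.
     - Epoxidise C4=C5 from the periphery with mCPBA.
     - Open the epoxide with Cp2TiCl, followed by β-H elimination, to give the 4-methylene-5-ol.
     - Apply Mitsunobu inversion if the configuration requires it.
     - Mesylate and displace by SN2 with 2-methoxyprop-2-yl hydroperoxide/CsOH, then release the hydroperoxide with mild acid.
3. **Step 8.**
   - Risks: enantiofacial control with acrolein, and survival of the primary alkyl iodide under Ni/Cr conditions.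
   - Fallback: set C14 by reduction instead of addition.
     - Carry the C2 halide as the bromide, using MgBr2 in step 3.
     - Run an achiral Ni/Cr coupling.
     - Oxidise with Dess–Martin periodinane to the cross-conjugated dienone.
     - Reduce with a CBS catalyst.
     - Exchange Br for I with NaI after the RCM.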